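At early times the zeta and theta runs stand level, with 90.2% and 90.5% of the starting material left at 5.00 min. They part later, when each stops on its own plateau.

common to all: starting material 0.10 M; free catalyst 0.1 mol%

| flask | second substrate | solid reagent | remark | time |
|---|---|---|---|---|
| zeta | 1 equiv | 0.55 equiv | run made earlier |  |
| theta | 1 equiv | 0.83 equiv | run made earlier |  |
| flask | 1.00 equiv | 1.10 equiv |  | 1.0 h |

| run | time / min | starting material / % | target / % | uncatalysed product / % |
|---|---|---|---|---|
| zeta | 5.00 | 90.2 | 2.7 | 6.6 |
| zeta | 15.0 | 76.1 | 8.4 | 15.0 |
| zeta | 30.0 | 76.6 | 7.4 | 14.6 |
| zeta | 40.0 | 76.3 | 7.6 | 15.3 |
| zeta | 60.0 | 76.7 | 8.6 | 15.8 |
| theta | 5.00 | 90.5 | 2.8 | 6.2 |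
| theta | 15.0 | 72.6 | 9.1 | 18.1 |
| theta | 30.0 | 65.1 | 12.8 | 21.9 |
| theta | 40.0 | 64.9 | 13.2 | 22.1 |
| theta | 60.0 | 64.5 | 12.7 | 21.6 |

(scatter of a reading: 0.5 percentage points)

- given per volume of solution although it is solid: solid reagent
- what may be going on: starting material + free catalyst <-> catalyst intermediate A; partner + catalyst intermediate A -> free catalyst + target; second substrate + free catalyst <-> catalyst intermediate B; partner + catalyst intermediate B -> free catalyst + second product; solid reagent <-> partner; starting material + partner -> uncatalysed product
- at the start none of the solid reagent is in solution
- the reaction counts as stopped when no species that holds the starting material changes by six tenths of a point or more over the second half of the time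

- which holds at 1.0 h: what has brought the reaction to rest, or that it has not come to rest (for what has run out or reacted, a solid counts together with what of it has only dissolved) (the partner has run out first / no working catalyst is left / it is still moving / all of the starting material has reacted / forward and back rates have come level)
- part of the starting material gone at 1.0 h
- the target standing at 1.0 h, as a percentage of the starting material charged
- the uncatalysed product standing at 1.0 h, as a percentage of the starting material charged
- amount of target if the flask were left three thousand times as long, in percent of the starting material charged

I read each plateau as a count of the solid reagent, which behaves as the limiting reagent. The theta plateau gives a take-up of 0.424, meaning the fraction of the starting material consumed at rest per equivalent of solid reagent charged, with 1 equiv of second substrate. The zeta plateau gives 0.427, so these two readings agree.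

Now I turn the question round and ask what another ending would need. To consume all the starting material with this flask's 1.10 equiv of solid, the take-up would have to be 0.909, about twice what I read. To be still moving, the flask would have to go on consuming starting material until about 30.0 min or later, since the stopping rule looks at the second half of the time. Theta had consumed 27.4% by 15.0 min; if the flask keeps that average pace up to my take-up, I estimate that it reaches its plateau at 25.5 min, which is 4.49 min inside that line.

Theta's plateau is the large part of my estimate, and the extra 0.270 equivalents of solid add a correction of 11 percentage points. My reckoning is therefore a conversion of 46.6%, a little above the forecast's.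

The forecast says the partner has run out first, with conversion 46%, target 18.5%, uncatalysed product 27.4% and long-time target 18.5%, on the ground that “the solid should therefore be gone by about 30 min”.

In the flask, the partner has run out first, with 0% of the partner left: conversion 46.1%, target 18.3%, uncatalysed product 27.8% and long-time target 18.3%.

    starting material + free catalyst ⇌ catalyst intermediate A (K = 5.90 /M, k = 5470 /M/s)
    partner + catalyst intermediate A → free catalyst + target (k = 1850 /M/s)
    second substrate + free catalyst ⇌ catalyst intermediate B (K = 370 /M, k = 582 /M/s)
    partner + catalyst intermediate B → free catalyst + second product (k = 152 /M/s)
    solid reagent ⇌ partner, rate k5*(cs5 - [partner]) while solid is left; crystals form when [partner] > cs5 (solubility = 7.30 mM, k = 0.0167 /s)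
    starting material + partner → uncatalysed product (k = 0.0806 /M/s)

The flask's take-up is 0.419, level with the reading from theta, and its solid stands at 0% of its charge at 0.500 h. The flask's target stays low because the second substrate binds the free catalyst as catalyst intermediate B, the resting state, which holds 94.2% of the catalyst at 0.100 h, while the reaction is running; the run without that binding gives 91.3% target against 18.3%. In the neighbouring flask with 1.70 equiv of second substrate and the same solid, the take-up is lower, at 0.366, with target 10.1%.

(Readings and results were generated by integration on assumed constants; noise was put on by code.)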